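**Retrosynthetic overview**
1. Target 17 ⇐ acetylation of 16 ⇐ hydroxyl-directed epoxidation of Z-allylic alcohol 15: the key step, forming both oxirane C–O bonds and C4/C5 (last ring).
2. 15 ⇐ site-selective angeloylation of diol 12 ⇐ γ-hydroxy Z-enone 10 by a new 1,4-chelation-controlled reduction (sets C6).
3. 10 ⇐ dialkenylcyclohexenediol 7 by anionic oxy-Cope ring expansion (ten-membered ring, E-olefin, C7 by chirality transfer).
4. 7 ⇐ enone 4 + bromide 5; 4 ⇐ (R)-carvone 1 by Luche reduction, Mitsunobu C–O inversion (sets C3) and allylic C–H oxidation (C6 oxygen).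
5. Ring order: cyclohexene (from carvone) → cyclodecadiene (oxy-Cope) → oxirane (epoxidation).

Assumption: 2-bromo-3-methylbut-1-ene (5) and angelic acid (13) are bought as catalogue chemicals.
Names from 9 on use germacrane locants: ring C1=C10(CH3)–C9–C8–C7(isopropyl)–C6–C5–C4(CH3)–C3–C2. The stereochemical arguments for steps 5, 6 and 8 are hand-built conformational models, not calculations.

**Step 1**
Reactants: 1 (R)-(−)-carvone
Product: 2 (1R,5R)-2-methyl-5-(prop-1-en-2-yl)cyclohex-2-en-1-ol
Conditions: NaBH4, CeCl3·7H2O, MeOH, 0 °C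
Reagents that add atoms: none
Why: Luche reduction gives clean 1,2-hydride addition, axial on the half-chair with equatorial isopropenyl, so the cis allylic alcohol (new centre 1R) is formed with high selectivity.

**Step 2**
Reactants: 2 (1R,5R)-2-methyl-5-(prop-1-en-2-yl)cyclohex-2-en-1-ol
Product: 3 (1S,5R)-2-methyl-5-(prop-1-en-2-yl)cyclohex-2-en-1-yl acetate
Conditions: AcOH, PPh3, DIAD, THF, 0 → 25 °C
Reagents that add atoms: acetic acid CC(=O)O
Why: Mitsunobu reaction, in which acetate displaces the alkoxyphosphonium by SN2 with inversion, forms the C–O bond that becomes C3–O of the target and sets it S.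

**Step 3**
Reactants: 3 (1S,5R)-2-methyl-5-(prop-1-en-2-yl)cyclohex-2-en-1-yl acetate
Product: 4 (1S,5R)-2-methyl-4-oxo-5-(prop-1-en-2-yl)cyclohex-2-en-1-yl acetate
Conditions: Rh2(cap)4 (cap = caprolactamate, 1 mol %), t-BuOOH (5 equiv, decane), CH2Cl2, 25 °C
Reagents that add atoms: tert-butyl hydroperoxide CC(C)(C)OO
Why: Allylic C–H oxidation (Kharasch–Sosnovsky-type tert-butylperoxyl radical chain) converts the only ring CH2 next to the vinylic CH into the carbonyl that later becomes the C6 oxygen, the acetoxy-bearing C–H being deactivated and the base-free medium sparing the epimerisable C5 centre; no stereocentre is formed.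

**Step 4**
Reactants: 4 (1S,5R)-2-methyl-4-oxo-5-(prop-1-en-2-yl)cyclohex-2-en-1-yl acetate; 5 2-bromo-3-methylbut-1-ene
Product: 7 (1R,4S,6R)-3-methyl-1-(3-methylbut-1-en-2-yl)-6-(prop-1-en-2-yl)cyclohex-2-ene-1,4-diol, via alkenyl Grignard reagent 6 (not isolated)
Conditions: 5 (3.5 equiv), Mg, THF, 40 °C; CeCl3 (3.5 equiv), −78 °C; then 4, −78 → 0 °C; aq NH4Cl
Reagents that add atoms: none
Why: Imamoto-type organocerium 1,2-addition (CeCl3 suppresses enolisation of the doubly activated C5–H) from the face opposite the adjacent isopropenyl group sets the carbinol centre with the two alkenyl groups trans, as the chair oxy-Cope needs, and the excess reagent removes the acetate by double addition.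

**Step 5**
Reactants: 7 (1R,4S,6R)-3-methyl-1-(3-methylbut-1-en-2-yl)-6-(prop-1-en-2-yl)cyclohex-2-ene-1,4-diol
Product: 10 (3S,7S)-3-hydroxygermacra-1(10)E,4Z-dien-6-one, via dipotassium dialkoxide 8 (not isolated), via dipotassium enolate alkoxide 9 (not isolated)
Conditions: KH (2.5 equiv), 18-crown-6, THF, 0 → 25 °C; then AcOH, THF, −78 °C
Reagents that add atoms: none
Why: Anionic oxy-Cope rearrangement ([3,3]-sigmatropic, chair transition state with both alkenyl groups equatorial) expands the ring by four atoms, gives the E C1=C10 olefin, keeps the ring-derived Z C4=C5 olefin and delivers a ring-trans enolate whose planar chirality is locked (the isopropyl group cannot swing through the ring), so kinetic protonation on its outer face relays the configuration of the former isopropenyl-bearing carbon to C7 (S).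

**Step 6**
Reactants: 10 (3S,7S)-3-hydroxygermacra-1(10)E,4Z-dien-6-one
Product: 12 (3S,6R,7S)-germacra-1(10)E,4Z-diene-3,6-diol, via diethylboron chelate 11 (not isolated)
Conditions: Et2BOMe (1.2 equiv), THF/MeOH (4:1), −78 °C; then NaBH4 (1.5 equiv), −78 °C; AcOH quench, MeOH co-evaporation
Reagents that add atoms: none
Why: Proposed new method: a 1,4-chelation-controlled reduction (vinylogous Narasaka–Prasad reduction, the closest known reaction being the Et2BOMe/NaBH4 syn-reduction of β-hydroxy ketones) in which the diethylborinate of the C3 hydroxyl binds the C6 carbonyl across the Z-olefin in a seven-membered chelate, turning both oxygens into the cleft of the cis-olefin and both ring arms to one face, so that external hydride adds to the activated carbonyl from the opposite, peripheral face (past H7, not past the isopropyl group) and gives the 3,6-syn diol with C6 R, whereas the unchelated ketone is expected to be attacked from the other face.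

**Step 7**
Reactants: 12 (3S,6R,7S)-germacra-1(10)E,4Z-diene-3,6-diol; 13 angelic acid
Product: 15 (3S,6R,7S)-6-hydroxygermacra-1(10)E,4Z-dien-3-yl angelate, via mixed anhydride 14 (not isolated)
Conditions: 13 (1.1 equiv), 2,4,6-trichlorobenzoyl chloride (1.1 equiv), Et3N (2.2 equiv), toluene, 25 °C; then 12, 60 °C (no DMAP)
Reagents that add atoms: none
Why: Yamaguchi esterification without DMAP avoids angelate-to-tiglate isomerisation, and the bulky mixed anhydride acylates the less hindered C3 hydroxyl (flanked by CH2 and the planar C4) in preference to the C6 hydroxyl next to the isopropyl-bearing C7; no stereocentre changes.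

**Step 8**
Reactants: 15 (3S,6R,7S)-6-hydroxygermacra-1(10)E,4Z-dien-3-yl angelate
Product: 16 (3S,4R,5S,6R,7S)-4,5-epoxy-6-hydroxygermacr-1(10)E-en-3-yl angelate
Conditions: VO(acac)2 (5 mol %), t-BuOOH (1.5 equiv, decane), CH2Cl2, 0 °C
Reagents that add atoms: tert-butyl hydroperoxide CC(C)(C)OO
Why: Sharpless–Michaelson hydroxyl-directed epoxidation: the vanadate ester of the C6 alcohol delivers oxygen only to the adjacent Z-olefin (the remote C1=C10 olefin and the electron-poor angelate stay untouched) through the A(1,3)-minimised rotamer with H6 in the olefin plane, i.e. syn to O6 on the open face opposite the ring, giving the threo cis-epoxide with C4 R and C5 S.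

**Step 9**
Reactants: 16 (3S,4R,5S,6R,7S)-4,5-epoxy-6-hydroxygermacr-1(10)E-en-3-yl angelate
Product: 17 (3S,4R,5S,6R,7S)-6-acetoxy-4,5-epoxygermacr-1(10)E-en-3-yl angelate
Conditions: Ac2O, pyridine, DMAP (cat.), CH2Cl2, 0 → 25 °C
Reagents that add atoms: acetic anhydride CC(=O)OC(C)=O
Why: Nucleophile-catalysed acetylation of the one remaining secondary alcohol under non-acidic conditions leaves the epoxide, the angelate and all stereocentres untouched and gives the target.

**Compound list**
1 | (R)-(−)-carvone, (5R)-2-methyl-5-(prop-1-en-2-yl)cyclohex-2-en-1-one | C=C(C)[C@@H]1CC=C(C)C(=O)C1 | starting material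
2 | (1R,5R)-2-methyl-5-(prop-1-en-2-yl)cyclohex-2-en-1-ol (cis-carveol) | C=C(C)[C@@H]1CC=C(C)[C@H](O)C1 | intermediate
3 | (1S,5R)-2-methyl-5-(prop-1-en-2-yl)cyclohex-2-en-1-yl acetate (trans-carvyl acetate) | C=C(C)[C@@H]1CC=C(C)[C@@H](OC(C)=O)C1 | intermediate
4 | (1S,5R)-2-methyl-4-oxo-5-(prop-1-en-2-yl)cyclohex-2-en-1-yl acetate | C=C(C)[C@@H]1C(=O)C=C(C)[C@@H](OC(C)=O)C1 | intermediate
5 | 2-bromo-3-methylbut-1-ene | C=C(Br)C(C)C | starting material
6 | (3-methylbut-1-en-2-yl)magnesium bromide | CC(C)C(=C)[Mg]Br | intermediate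
7 | (1R,4S,6R)-3-methyl-1-(3-methylbut-1-en-2-yl)-6-(prop-1-en-2-yl)cyclohex-2-ene-1,4-diol | C=C(C)[C@@H]1[C@@](O)(C(=C)C(C)C)C=C(C)[C@@H](O)C1 | intermediate
8 | dipotassium (1R,4S,6R)-3-methyl-1-(3-methylbut-1-en-2-yl)-6-(prop-1-en-2-yl)cyclohex-2-ene-1,4-diolate | C=C(C)[C@@H]1[C@@]([O-])(C(=C)C(C)C)C=C(C)[C@@H]([O-])C1.[K+].[K+] | intermediate
9 | dipotassium (3S)-germacra-1(10)E,4Z,6-triene-3,6-diolate (ring-trans C6=C7 enolate) | [O-][C@H]1C/C=C(\C)CC/C(C(C)C)=C(\[O-])/C=C1/C.[K+].[K+] | intermediate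
10 | (3S,7S)-3-hydroxygermacra-1(10)E,4Z-dien-6-one | O[C@H]1C/C=C(\C)CC[C@@H](C(C)C)C(=O)/C=C1/C | intermediate
11 | O3-diethylboryl derivative of 10 (boron chelated by the C6 carbonyl) | CCB(CC)O[C@H]1C/C=C(\C)CC[C@@H](C(C)C)C(=O)/C=C1/C | intermediate
12 | (3S,6R,7S)-germacra-1(10)E,4Z-diene-3,6-diol | O[C@H]1C/C=C(\C)CC[C@@H](C(C)C)[C@@H](O)/C=C1/C | intermediate
13 | angelic acid, (Z)-2-methylbut-2-enoic acid | C/C=C(/C)C(=O)O | starting material
14 | (Z)-2-methylbut-2-enoic 2,4,6-trichlorobenzoic anhydride | C/C=C(/C)C(=O)OC(=O)c1c(Cl)cc(Cl)cc1Cl | intermediate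
15 | (3S,6R,7S)-6-hydroxygermacra-1(10)E,4Z-dien-3-yl angelate | C/C=C(/C)C(=O)O[C@H]1C/C=C(\C)CC[C@@H](C(C)C)[C@@H](O)/C=C1/C | intermediate
16 | (3S,4R,5S,6R,7S)-4,5-epoxy-6-hydroxygermacr-1(10)E-en-3-yl angelate | C/C=C(/C)C(=O)O[C@H]1C/C=C(\C)CC[C@@H](C(C)C)[C@@H](O)[C@@H]2O[C@]12C | intermediate
17 | (3S,4R,5S,6R,7S)-6-acetoxy-4,5-epoxygermacr-1(10)E-en-3-yl angelate | C/C=C(/C)C(=O)O[C@H]1C/C=C(\C)CC[C@@H](C(C)C)[C@@H](OC(C)=O)[C@@H]2O[C@]12C | target

**Totals**
Total step count: 9. Longest linear sequence: 9 steps (1 → 17); 5 and 13 are bought.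

**Three steps most likely to fail**

Step 5 (oxy-Cope and relay to C7). The C7 configuration rests on outer-face protonation of a locked planar-chiral enolate; tautomerisation on work-up could erode it, and base equilibration of the free γ-hydroxy enone is unsafe (1,4-dione formation). The fallback replaces substrate-controlled protonation by catalyst-controlled dynamic kinetic resolution. It sets out from 10 taken as a C7 epimer mixture. Silylation (TBSCl, imidazole, DMF) gives (3S,7RS)-3-(tert-butyldimethylsilyloxy)germacra-1(10)E,4Z-dien-6-one F1. Asymmetric hydrogenation (RuCl2[(S)-xylbinap][(S)-daipen], KOtBu, iPrOH, H2 8 atm; catalyst enantiomer chosen as the one matched to the 6R carbinol) equilibrates C7 through the enolate while the catalyst selects the carbonyl face and the 6,7-cis product, giving (3S,6R,7S)-3-(tert-butyldimethylsilyloxy)germacra-1(10)E,4Z-dien-6-ol F2. TBAF in THF then gives diol 12, where the route is rejoined.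

Step 6 (the proposed new reduction). The chelate may not form (10 can rest as its transannular hemiketal) or hydride may be delivered from the wrong face. The fallback uses known chemistry and inverts C6 by substitution. It sets out from 10. TBSCl and imidazole give (3S,7S)-3-(tert-butyldimethylsilyloxy)germacra-1(10)E,4Z-dien-6-one F3. Luche reduction (NaBH4, CeCl3·7H2O, MeOH) of this unchelated ketone from the open face gives (3S,6S,7S)-3-(tert-butyldimethylsilyloxy)germacra-1(10)E,4Z-dien-6-ol F4. Mitsunobu inversion (4-nitrobenzoic acid, PPh3, DIAD) gives (3S,6R,7S)-3-(tert-butyldimethylsilyloxy)germacra-1(10)E,4Z-dien-6-yl 4-nitrobenzoate F5. Methanolysis (K2CO3, MeOH) gives the alcohol F2 described above, and TBAF returns diol 12.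

Step 7 (site-selective angeloylation). Acylation may not discriminate the two allylic hydroxyls well enough, or the angelate may isomerise at 60 °C. The fallback moves the angelate to the last step, where no site selection is needed. It sets out from 12. TBSCl (1.05 equiv), imidazole, CH2Cl2, −20 °C silylates the less hindered C3 hydroxyl to give F2 (as above). VO(acac)2 and t-BuOOH give (3S,4S,5S,6R,7S)-3-(tert-butyldimethylsilyloxy)-4,5-epoxygermacr-1(10)E-en-6-ol F6. Ac2O, pyridine and DMAP give (3S,4S,5S,6R,7S)-3-(tert-butyldimethylsilyloxy)-4,5-epoxygermacr-1(10)E-en-6-yl acetate F7. TBAF gives (3S,4R,5S,6R,7S)-6-acetoxy-4,5-epoxygermacr-1(10)E-en-3-ol F8. Yamaguchi esterification (13, 2,4,6-trichlorobenzoyl chloride, Et3N, toluene, 80 °C) returns the route at target 17.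

**Further compounds**
F1 | step 5 | (3S,7RS)-3-(tert-butyldimethylsilyloxy)germacra-1(10)E,4Z-dien-6-one | CC(C)(C)[Si](C)(C)O[C@H]1C/C=C(\C)CCC(C(C)C)C(=O)/C=C1/C
F2 | step 5 | (3S,6R,7S)-3-(tert-butyldimethylsilyloxy)germacra-1(10)E,4Z-dien-6-ol | CC(C)(C)[Si](C)(C)O[C@H]1C/C=C(\C)CC[C@@H](C(C)C)[C@@H](O)/C=C1/C
F3 | step 6 | (3S,7S)-3-(tert-butyldimethylsilyloxy)germacra-1(10)E,4Z-dien-6-one | CC(C)(C)[Si](C)(C)O[C@H]1C/C=C(\C)CC[C@@H](C(C)C)C(=O)/C=C1/C
F4 | step 6 | (3S,6S,7S)-3-(tert-butyldimethylsilyloxy)germacra-1(10)E,4Z-dien-6-ol | CC(C)(C)[Si](C)(C)O[C@H]1C/C=C(\C)CC[C@@H](C(C)C)[C@H](O)/C=C1/C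
F5 | step 6 | (3S,6R,7S)-3-(tert-butyldimethylsilyloxy)germacra-1(10)E,4Z-dien-6-yl 4-nitrobenzoate | CC(C)(C)[Si](C)(C)O[C@H]1C/C=C(\C)CC[C@@H](C(C)C)[C@@H](OC(=O)c2ccc(cc2)[N+](=O)[O-])/C=C1/C
F6 | step 7 | (3S,4S,5S,6R,7S)-3-(tert-butyldimethylsilyloxy)-4,5-epoxygermacr-1(10)E-en-6-ol | CC(C)(C)[Si](C)(C)O[C@H]1C/C=C(\C)CC[C@@H](C(C)C)[C@@H](O)[C@@H]2O[C@]12C
F7 | step 7 | (3S,4S,5S,6R,7S)-3-(tert-butyldimethylsilyloxy)-4,5-epoxygermacr-1(10)E-en-6-yl acetate | CC(C)(C)[Si](C)(C)O[C@H]1C/C=C(\C)CC[C@@H](C(C)C)[C@@H](OC(C)=O)[C@@H]2O[C@]12C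
F8 | step 7 | (3S,4R,5S,6R,7S)-6-acetoxy-4,5-epoxygermacr-1(10)E-en-3-ol | O[C@H]1C/C=C(\C)CC[C@@H](C(C)C)[C@@H](OC(C)=O)[C@@H]2O[C@]12C
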